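## Retrosynthetic overview

1. The last skeletal bond made is the ester C–O bond. After removal of two TBS groups, the target divides into the primary alcohol of an O-silylated syn-1,3-diol and (Z)-2-(silyloxymethyl)but-2-enoic acid. A Mitsunobu reaction joins them, so the angelate-type Z acyl unit is never activated.
2. The key C–C bond is carbinol C–Cα of the diol. It comes from an intermolecular Evans boron syn-aldol between veratraldehyde and the N-[(E)-5-(3,4-dimethoxyphenyl)pent-4-enoyl] imide of (S)-4-benzyloxazolidin-2-one. This step sets both stereocentres, and LiBH4 later turns the imide C=O into CH2OH.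
3. The (E)-5-arylpent-4-enoyl chain comes from a Johnson–Claisen rearrangement of the vinyl Grignard adduct of veratraldehyde, which sets the E styrene.
4. The Z acid comes from crotonaldehyde through (Z)-2-iodobut-2-en-1-ol, then I/Li exchange and CO2 capture with retention (CH3 cis to CO2H, trans to CH2O).
5. No ring is formed. Both arenes are bought intact in veratraldehyde, and the oxazolidinone ring is a purchased, recovered auxiliary.

Assumption: ill-defined borate esters of the two borohydride reductions and catalyst-bound species (DMAP, propionic acid) are not numbered; every other in-flask species is.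

## Route

Step 1
Reactants: 1 3,4-dimethoxybenzaldehyde (veratraldehyde); 2 vinylmagnesium bromide
Product: 4 rac-1-(3,4-dimethoxyphenyl)prop-2-en-1-ol, via bromomagnesium alkoxide 3 (not isolated)
Conditions: 2 (1.2 equiv, 1 M in THF), THF, 0 °C, 1 h; then H2O/sat. aq. NH4Cl
Reagents that add atoms: none
Why: Grignard 1,2-addition of a vinyl nucleophile to an aromatic aldehyde is fast and clean, and the new carbinol centre may be racemic because step 2 erases it.

Step 2
Reactants: 4 rac-1-(3,4-dimethoxyphenyl)prop-2-en-1-ol; 5 triethyl orthoacetate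
Product: 8 ethyl (E)-5-(3,4-dimethoxyphenyl)pent-4-enoate, via mixed orthoester 6 (not isolated), via ketene acetal 7 (not isolated)
Conditions: 5 (6 equiv, neat), EtCO2H (0.05 equiv), 135–140 °C, EtOH distilled off, 3–4 h
Reagents that add atoms: none
Why: The Johnson–Claisen orthoester [3,3]-rearrangement runs through a chair with the aryl group pseudo-equatorial, so the carbinol centre is traded for the conjugated E styrene (typically >20:1) while the two-carbon ester arm is added.

Step 3
Reactants: 8 ethyl (E)-5-(3,4-dimethoxyphenyl)pent-4-enoate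
Product: 10 (E)-5-(3,4-dimethoxyphenyl)pent-4-enoic acid, via lithium pentenoate 9 (not isolated)
Conditions: LiOH·H2O (3 equiv), THF/MeOH/H2O 3:1:1, rt; then 1 M HCl to pH 2–3; recrystallise
Reagents that add atoms: lithium hydroxide, [Li+].[OH-]
Why: This is a plain saponification (BAc2) of an unhindered ethyl ester with nothing else base-sensitive present, and the crystalline acid allows any trace of Z isomer to be removed.

Step 4
Reactants: 10 (E)-5-(3,4-dimethoxyphenyl)pent-4-enoic acid; 11 (S)-4-benzyloxazolidin-2-one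
Product: 13 (S)-4-benzyl-3-[(E)-5-(3,4-dimethoxyphenyl)pent-4-enoyl]oxazolidin-2-one, via mixed pivalic anhydride 12 (not isolated)
Conditions: PivCl (1.05 equiv), Et3N (2.5 equiv), THF, −20 °C, 1 h; then LiCl (1.1 equiv), 11 (1.0 equiv), −20 °C → rt, 12 h
Reagents that add atoms: pivaloyl chloride, CC(C)(C)C(=O)Cl (its acyl group sits only in intermediate 12, not in 13)
Why: In this N-acylation of the Evans auxiliary by the mixed-anhydride/LiCl method the oxazolidinone attacks only the unhindered carbonyl of 12, and the auxiliary stereocentre is not touched.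

Step 5
Reactants: 13 (S)-4-benzyl-3-[(E)-5-(3,4-dimethoxyphenyl)pent-4-enoyl]oxazolidin-2-one; 1 3,4-dimethoxybenzaldehyde
Product: 16 (S)-4-benzyl-3-{(2S,4E)-5-(3,4-dimethoxyphenyl)-2-[(S)-(3,4-dimethoxyphenyl)(hydroxy)methyl]pent-4-enoyl}oxazolidin-2-one, via (Z)-dibutylboron enolate 14 (not isolated), via dibutylboron aldolate 15 (not isolated)
Conditions: Bu2BOTf (1.2 equiv), Et3N (1.4 equiv), CH2Cl2, 0 °C, 45 min; 1 (1.2 equiv), −78 °C 1 h → 0 °C 2 h; pH 7 buffer/MeOH/30 % H2O2, 0 °C
Reagents that add atoms: dibutylboron triflate, CCCCB(CCCC)OS(=O)(=O)C(F)(F)F (boron and butyl groups sit only in 14 and 15, not in 16)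
Why: In this Evans syn aldol reaction soft enolisation gives only the (Z)-boron enolate, which adds through a closed Zimmerman–Traxler chair with the auxiliary dipole opposed and the benzyl group shielding one face, so both new centres are set as (2S,3S)-syn (usually >20:1 dr), the same sense as the benzaldehyde aldol of the (S)-benzyl auxiliary.

Step 6
Reactants: 16 Evans syn aldol adduct
Product: 17 (S)-4-benzyl-3-{(2S,4E)-2-[(S)-(tert-butyldimethylsilyloxy)(3,4-dimethoxyphenyl)methyl]-5-(3,4-dimethoxyphenyl)pent-4-enoyl}oxazolidin-2-one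
Conditions: TBSOTf (1.3 equiv), 2,6-lutidine (2 equiv), CH2Cl2, −78 → 0 °C
Reagents that add atoms: tert-butyldimethylsilyl triflate, CC(C)(C)[Si](C)(C)OS(=O)(=O)C(F)(F)F
Why: Silyl ether formation with the triflate and a non-nucleophilic base caps the hindered, retro-aldol-prone and easily ionised benzylic alcohol under non-acidic, non-epimerising conditions.

Step 7
Reactants: 17 O-TBS aldol imide
Product: 19 (2R,4E)-2-[(S)-(tert-butyldimethylsilyloxy)(3,4-dimethoxyphenyl)methyl]-5-(3,4-dimethoxyphenyl)pent-4-en-1-ol, via silyloxy aldehyde 18 (not isolated)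
Conditions: LiBH4 (2.5 equiv), MeOH (2.5 equiv), THF, 0 °C, 3 h; sat. aq. NH4Cl
Reagents that add atoms: none
Why: Reductive auxiliary cleavage with LiBH4/MeOH attacks the exocyclic imide carbonyl and leaves styrene, silyl ether and both stereocentres unchanged, the α-centre changing descriptor from S to R only through the CIP priority switch.

Step 8
Reactants: 20 (E)-crotonaldehyde
Product: 21 (Z)-2-iodobut-2-enal
Conditions: I2 (1.5 equiv), K2CO3 (1.2 equiv), DMAP (0.2 equiv), THF/H2O 1:1, rt, 3 h
Reagents that add atoms: iodine, II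
Why: This Baylis–Hillman-type α-iodination (DMAP conjugate addition, enolate iodination, E1cB loss of DMAP) gives the thermodynamically preferred Z iodoenal in which CHO stays trans to CH3.

Step 9
Reactants: 21 (Z)-2-iodobut-2-enal
Product: 22 (Z)-2-iodobut-2-en-1-ol
Conditions: NaBH4 (0.6 equiv), THF/H2O 9:1, 0 °C, 30 min
Reagents that add atoms: none
Why: Borohydride 1,2-reduction of the aldehyde is far faster than conjugate reduction or C–I cleavage, so the alkene geometry is kept.

Step 10
Reactants: 22 (Z)-2-iodobut-2-en-1-ol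
Product: 23 (Z)-tert-butyl[(2-iodobut-2-en-1-yl)oxy]dimethylsilane
Conditions: TBSCl (1.2 equiv), imidazole (2 equiv), CH2Cl2, 0 °C → rt
Reagents that add atoms: tert-butyldimethylsilyl chloride, CC(C)(C)[Si](C)(C)Cl
Why: Standard TBSCl/imidazole silylation of a primary allylic alcohol installs a group that tolerates t-BuLi at −78 °C and leaves in the same final fluoride step as the benzylic TBS group.

Step 11
Reactants: 23 (Z)-tert-butyl[(2-iodobut-2-en-1-yl)oxy]dimethylsilane
Product: 26 (Z)-2-[(tert-butyldimethylsilyloxy)methyl]but-2-enoic acid, via alkenyllithium 24 (not isolated), via lithium butenoate 25 (not isolated)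
Conditions: t-BuLi (2.1 equiv), Et2O, −78 °C, 20 min; dry CO2, −78 → 0 °C; cold 1 M HCl to pH 3–4, immediate extraction
Reagents that add atoms: carbon dioxide, O=C=O; tert-butyllithium, [Li]C(C)(C)C (lithium sits only in 24 and 25)
Why: Iodine–lithium exchange and carboxylation of the configurationally stable alkenyllithium both proceed with retention, so CO2H takes the place of iodine cis to CH3 (the logic of the classical angelic acid synthesis), and the low temperature suppresses O→C silyl migration.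

Step 12
Reactants: 19 primary alcohol; 26 (Z)-2-[(tert-butyldimethylsilyloxy)methyl]but-2-enoic acid
Product: 28 (2R,4E)-2-[(S)-(tert-butyldimethylsilyloxy)(3,4-dimethoxyphenyl)methyl]-5-(3,4-dimethoxyphenyl)pent-4-en-1-yl (Z)-2-[(tert-butyldimethylsilyloxy)methyl]but-2-enoate, via alkoxyphosphonium carboxylate 27 (not isolated)
Conditions: 26 (1.3 equiv), PPh3 (1.5 equiv), DIAD (1.5 equiv, added last), THF, 0 °C → rt, 8 h
Reagents that add atoms: triphenylphosphine, c1ccccc1P(c1ccccc1)c1ccccc1 (sits only in intermediate 27, not in 28)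
Why: In this Mitsunobu esterification the carboxylate displaces the alkoxyphosphonium group at a non-stereogenic primary CH2, so the acyl carbon is never activated, the Z alkene cannot leak to E by nucleophile addition–elimination, and neither stereocentre is touched.

Step 13
Reactants: 28 bis-TBS ester
Product: 30 CNP0417076.1 = (2R,4E)-5-(3,4-dimethoxyphenyl)-2-[(S)-(3,4-dimethoxyphenyl)(hydroxy)methyl]pent-4-en-1-yl (Z)-2-(hydroxymethyl)but-2-enoate, via benzylic mono-TBS ether 29 (not isolated)
Conditions: TBAF/AcOH 1:1 (4 equiv each, premixed), THF, 0 °C → rt, 12–24 h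
Reagents that add atoms: none
Why: Fluoride desilylation is driven by the Si–F bond and buffered by AcOH, so it removes first the primary allylic and then the benzylic TBS group without ionising the electron-rich benzylic alcohol, migrating the acyl group from the favoured primary position or isomerising either alkene.

## Compound list

1 | 3,4-dimethoxybenzaldehyde (veratraldehyde) | O=Cc1ccc(OC)c(OC)c1 | starting material
2 | vinylmagnesium bromide | C=C[Mg]Br | starting material
3 | bromomagnesium alkoxide of 4, racemic (not isolated) | C=CC(O[Mg]Br)c1ccc(OC)c(OC)c1 | intermediate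
4 | rac-1-(3,4-dimethoxyphenyl)prop-2-en-1-ol | C=CC(O)c1ccc(OC)c(OC)c1 | intermediate
5 | triethyl orthoacetate | CC(OCC)(OCC)OCC | starting material
6 | mixed orthoester, 1-(3,4-dimethoxyphenyl)allyl diethyl orthoacetate, racemic (not isolated) | CC(OCC)(OCC)OC(C=C)c1ccc(OC)c(OC)c1 | intermediate
7 | ketene acetal, 1-ethoxyvinyl 1-(3,4-dimethoxyphenyl)allyl ether, racemic (not isolated) | C=C(OCC)OC(C=C)c1ccc(OC)c(OC)c1 | intermediate
8 | ethyl (E)-5-(3,4-dimethoxyphenyl)pent-4-enoate | CCOC(=O)CC/C=C/c1ccc(OC)c(OC)c1 | intermediate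
9 | lithium (E)-5-(3,4-dimethoxyphenyl)pent-4-enoate (not isolated) | [Li+].[O-]C(=O)CC/C=C/c1ccc(OC)c(OC)c1 | intermediate
10 | (E)-5-(3,4-dimethoxyphenyl)pent-4-enoic acid | OC(=O)CC/C=C/c1ccc(OC)c(OC)c1 | intermediate
11 | (S)-4-benzyloxazolidin-2-one | O=C1N[C@@H](Cc2ccccc2)CO1 | starting material
12 | (E)-5-(3,4-dimethoxyphenyl)pent-4-enoic pivalic anhydride (not isolated) | CC(C)(C)C(=O)OC(=O)CC/C=C/c1ccc(OC)c(OC)c1 | intermediate
13 | (S)-4-benzyl-3-[(E)-5-(3,4-dimethoxyphenyl)pent-4-enoyl]oxazolidin-2-one | O=C(CC/C=C/c3ccc(OC)c(OC)c3)N1[C@@H](Cc2ccccc2)COC1=O | intermediate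
14 | (Z)-dibutylboron enolate of 13, O–B cis to the cinnamyl CH2 (not isolated) | CCCCB(CCCC)O/C(=C\C/C=C/c3ccc(OC)c(OC)c3)N1[C@@H](Cc2ccccc2)COC1=O | intermediate
15 | dibutylboron aldolate of 16 (not isolated) | O=C(N1[C@@H](Cc2ccccc2)COC1=O)[C@@H](C/C=C/c3ccc(OC)c(OC)c3)[C@H](OB(CCCC)CCCC)c4ccc(OC)c(OC)c4 | intermediate
16 | (S)-4-benzyl-3-{(2S,4E)-5-(3,4-dimethoxyphenyl)-2-[(S)-(3,4-dimethoxyphenyl)(hydroxy)methyl]pent-4-enoyl}oxazolidin-2-one | O=C(N1[C@@H](Cc2ccccc2)COC1=O)[C@@H](C/C=C/c3ccc(OC)c(OC)c3)[C@H](O)c4ccc(OC)c(OC)c4 | intermediate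
17 | O-TBS ether of 16, (2S) and benzylic (S) | O=C(N1[C@@H](Cc2ccccc2)COC1=O)[C@@H](C/C=C/c3ccc(OC)c(OC)c3)[C@H](O[Si](C)(C)C(C)(C)C)c4ccc(OC)c(OC)c4 | intermediate
18 | (2S,4E)-2-[(S)-(tert-butyldimethylsilyloxy)(3,4-dimethoxyphenyl)methyl]-5-(3,4-dimethoxyphenyl)pent-4-enal (not isolated) | O=C[C@@H](C/C=C/c1ccc(OC)c(OC)c1)[C@H](O[Si](C)(C)C(C)(C)C)c2ccc(OC)c(OC)c2 | intermediate
19 | (2R,4E)-2-[(S)-(tert-butyldimethylsilyloxy)(3,4-dimethoxyphenyl)methyl]-5-(3,4-dimethoxyphenyl)pent-4-en-1-ol | OC[C@@H](C/C=C/c1ccc(OC)c(OC)c1)[C@H](O[Si](C)(C)C(C)(C)C)c2ccc(OC)c(OC)c2 | intermediate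
20 | (E)-crotonaldehyde | C/C=C/C=O | starting material
21 | (Z)-2-iodobut-2-enal (I cis to CH3) | C/C=C(/C=O)I | intermediate
22 | (Z)-2-iodobut-2-en-1-ol | C/C=C(/CO)I | intermediate
23 | (Z)-tert-butyl[(2-iodobut-2-en-1-yl)oxy]dimethylsilane | C/C=C(/CO[Si](C)(C)C(C)(C)C)I | intermediate
24 | alkenyllithium, Li cis to CH3 (not isolated) | C/C=C(/CO[Si](C)(C)C(C)(C)C)[Li] | intermediate
25 | lithium (Z)-2-[(tert-butyldimethylsilyloxy)methyl]but-2-enoate (not isolated) | C/C=C(/CO[Si](C)(C)C(C)(C)C)C(=O)[O-].[Li+] | intermediate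
26 | (Z)-2-[(tert-butyldimethylsilyloxy)methyl]but-2-enoic acid (CH3 cis to CO2H) | C/C=C(/CO[Si](C)(C)C(C)(C)C)C(=O)O | intermediate
27 | triphenylphosphonium ether of 19 paired with the carboxylate of 26 (not isolated) | C/C=C(/CO[Si](C)(C)C(C)(C)C)C(=O)[O-].c1ccccc1[P+](c2ccccc2)(c3ccccc3)OC[C@@H](C/C=C/c4ccc(OC)c(OC)c4)[C@H](O[Si](C)(C)C(C)(C)C)c5ccc(OC)c(OC)c5 | intermediate
28 | bis-TBS ester, (2R), benzylic (S), 4E, acyl Z | C/C=C(/CO[Si](C)(C)C(C)(C)C)C(=O)OC[C@@H](C/C=C/c1ccc(OC)c(OC)c1)[C@H](O[Si](C)(C)C(C)(C)C)c2ccc(OC)c(OC)c2 | intermediate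
29 | benzylic mono-TBS ether of the target (not isolated) | C/C=C(/CO)C(=O)OC[C@@H](C/C=C/c1ccc(OC)c(OC)c1)[C@H](O[Si](C)(C)C(C)(C)C)c2ccc(OC)c(OC)c2 | intermediate
30 | CNP0417076.1, (2R,4E)-5-(3,4-dimethoxyphenyl)-2-[(S)-(3,4-dimethoxyphenyl)(hydroxy)methyl]pent-4-en-1-yl (Z)-2-(hydroxymethyl)but-2-enoate | C/C=C(/CO)C(=O)OC[C@@H](C/C=C/c1ccc(OC)c(OC)c1)[C@H](O)c1ccc(OC)c(OC)c1 | target

## Step count and weak points

Total step count: 13.

Longest linear sequence: 9 steps (steps 1–7, 12 and 13, from veratraldehyde). The acid branch (steps 8–11) joins at step 12.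

**Step 5 (Evans aldol).**
- Risk: veratraldehyde is a deactivated, Lewis-basic electrophile, so conversion can stall and the adduct can retro-aldolise.
- Scope: the fallback changes both the auxiliary and the enolate metal. It sets out from acid 10 and comes back at alcohol 19.
- Acylation: acid 10 is activated as in step 4 to mixed anhydride 12. This is intercepted (Et3N, cat. DMAP, THF) by commercial (S)-4-benzyl-1,3-thiazolidine-2-thione to give the N-acyl thiazolidinethione F1.
- Aldol: TiCl4 (1.05 equiv), i-Pr2NEt (1.1 equiv) and N-methylpyrrolidinone (1 equiv) in CH2Cl2 at 0 °C convert F1 into the chlorotitanium (Z)-enolate F2. This adds to 1 at −78 → 0 °C through the non-chelated chair to give the trichlorotitanium aldolate F3. An NH4Cl quench then gives the Evans-syn thiazolidinethione adduct F4, with the same (2S,3S) sense.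
- Return: TBSOTf/2,6-lutidine gives the O-TBS thiazolidinethione adduct F5. NaBH4 in THF/EtOH cleaves this very labile thioimide through aldehyde 18 to 19.
- Benefit: the strongly Lewis-acidic titanium activates the sluggish aldehyde, and the easier auxiliary removal also relieves step 7.

**Step 11 (alkenyllithium carboxylation).**
- Risk: protonation, O→C silyl migration or over-addition to the carboxylate would cost the Z acid.
- Scope: the fallback drops organolithium chemistry and the free acid altogether. It sets out from iodide 23 (with alcohol 19 as partner) and comes back at ester 28, so steps 11 and 12 are both skipped.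
- Method: this is a Pd-catalysed carbonylative esterification using Pd(PPh3)4 (10 mol %), CO (1 atm), Et3N and 19 (1.0 equiv) with 23 (1.5 equiv) in DMF at 55 °C.
- Stereochemistry: oxidative addition and CO insertion proceed with retention of alkene geometry, and the acylpalladium species is trapped by the primary alcohol.
- Compounds outside the list on this way: none F0.

**Step 13 (double desilylation).**
- Risk: the secondary benzylic TBS ether may be slow to leave, and forcing conditions risk acyl migration or ionisation of the veratryl carbinol.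
- Scope: the fallback never silylates the benzylic oxygen. It sets out from aldol adduct 16 and comes back at target 30.
- Reduction: LiBH4/MeOH in THF at 0 °C reduces 16 through the β-hydroxy aldehyde F6 to the syn-1,3-diol F7.
- Esterification: a Mitsunobu reaction with 26 (1.05 equiv of PPh3 and DIAD, THF, −10 → 0 °C) activates only the unhindered primary hydroxyl, as the primary alkoxyphosphonium carboxylate F8. This gives the mono-TBS ester with free benzylic hydroxyl F9.
- Deprotection: the single primary allylic TBS group of F9 is removed by TBAF/AcOH at 0 °C or Et3N·3HF at rt within a short time, giving 30.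

## Further compounds

F1 | step 5 | (E)-1-[(S)-4-benzyl-2-thioxo-1,3-thiazolidin-3-yl]-5-(3,4-dimethoxyphenyl)pent-4-en-1-one | O=C(CC/C=C/c3ccc(OC)c(OC)c3)N1[C@@H](Cc2ccccc2)CSC1=S
F2 | step 5 | chlorotitanium (Z)-enolate of F1 (not isolated) | Cl[Ti](Cl)(Cl)O/C(=C\C/C=C/c3ccc(OC)c(OC)c3)N1[C@@H](Cc2ccccc2)CSC1=S
F3 | step 5 | trichlorotitanium aldolate of F4 (not isolated) | O=C(N1[C@@H](Cc2ccccc2)CSC1=S)[C@@H](C/C=C/c3ccc(OC)c(OC)c3)[C@H](O[Ti](Cl)(Cl)Cl)c4ccc(OC)c(OC)c4
F4 | step 5 | (2S,4E)-1-[(S)-4-benzyl-2-thioxo-1,3-thiazolidin-3-yl]-5-(3,4-dimethoxyphenyl)-2-[(S)-(3,4-dimethoxyphenyl)(hydroxy)methyl]pent-4-en-1-one | O=C(N1[C@@H](Cc2ccccc2)CSC1=S)[C@@H](C/C=C/c3ccc(OC)c(OC)c3)[C@H](O)c4ccc(OC)c(OC)c4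
F5 | step 5 | O-TBS ether of F4 | O=C(N1[C@@H](Cc2ccccc2)CSC1=S)[C@@H](C/C=C/c3ccc(OC)c(OC)c3)[C@H](O[Si](C)(C)C(C)(C)C)c4ccc(OC)c(OC)c4
F0 | step 11 | none | none
F6 | step 13 | (2S,4E)-5-(3,4-dimethoxyphenyl)-2-[(S)-(3,4-dimethoxyphenyl)(hydroxy)methyl]pent-4-enal (not isolated) | O=C[C@@H](C/C=C/c1ccc(OC)c(OC)c1)[C@H](O)c2ccc(OC)c(OC)c2
F7 | step 13 | (1S,2R)-1-(3,4-dimethoxyphenyl)-2-[(E)-3-(3,4-dimethoxyphenyl)prop-2-en-1-yl]propane-1,3-diol | OC[C@@H](C/C=C/c1ccc(OC)c(OC)c1)[C@H](O)c2ccc(OC)c(OC)c2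
F8 | step 13 | primary triphenylphosphonium ether of F7 paired with the carboxylate of 26 (not isolated) | C/C=C(/CO[Si](C)(C)C(C)(C)C)C(=O)[O-].c1ccccc1[P+](c2ccccc2)(c3ccccc3)OC[C@@H](C/C=C/c4ccc(OC)c(OC)c4)[C@H](O)c5ccc(OC)c(OC)c5
F9 | step 13 | (2R,4E)-5-(3,4-dimethoxyphenyl)-2-[(S)-(3,4-dimethoxyphenyl)(hydroxy)methyl]pent-4-en-1-yl (Z)-2-[(tert-butyldimethylsilyloxy)methyl]but-2-enoate | C/C=C(/CO[Si](C)(C)C(C)(C)C)C(=O)OC[C@@H](C/C=C/c1ccc(OC)c(OC)c1)[C@H](O)c2ccc(OC)c(OC)c2
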